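Late in the theta run, J and E together stand at 95.0 % of the charge. The gap is 2.50 mM, against a charge of D of 2.5 mM. In the zeta run the gap is 11.0 mM, against 10 mM. So D seems to take E about one to one, and at c_D = 5.00 mM I set the ceiling of c_J at 45.0 mM.

in all of them: G 0.028 mol%

| run | E | D | remark | time |
|---|---|---|---|---|
| theta | 0.050 M (in portions, 3) | 2.5 mM | run made earlier; portions every 2.0 h |  |
| zeta | 0.050 M (in portions, 3) | 10 mM | run made earlier; portions every 2.0 h |  |
| delta | 0.075 M (in portions, 3) | 5 mM | run made earlier; portions every 2.0 h |  |
| north-west | 0.050 M (in portions, 3) | 5.00 mM | the portions of E follow each other after 2.0 h, the first at the start | 30 h |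
| south-east | 0.050 M (in portions, 3) | 5.00 mM | the portions of E follow each other after 4.0 h, the first at the start | 30 h |
| west | 0.050 M (in portions, 3) | 5.00 mM | the portions of E follow each other after 8.0 h, the first at the start | 30 h |
| north-east | 0.050 M (in portions, 3) | 5.00 mM | the portions of E follow each other after 15 h, the first at the start | 30 h |

- theta (time / h: J / %, E / %): 5.00: 22, 73; 10.0: 46, 47; 15.0: 66, 29; 20.0: 81, 16; 25.0: 90, 5; 30.0: 92, 2; 40.0: 94, 1
- zeta (time / h: J / %, E / %): 2.00: 6, 12; 6.00: 23, 57; 10.0: 43, 40; 15.0: 59, 23; 20.0: 71, 8; 30.0: 76, 3; 40.0: 78, 0
- delta (time / h: J / %, E / %): 3.00: 12, 46; 10.0: 52, 40; 15.0: 77, 18; 25.0: 90, 2; 40.0: 94, 0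

(scatter of a reading: 1.5 percentage points)

- the analysis behind the earlier runs scatters by 1.5 percentage points, standard deviation
- "hardly changes" means that all values lie within two and a half points (for a concentration: within two and a half percent of the largest)

- [J] at the end for north-west, south-east, west, north-east, in this order
- how that number moves from the first to the last of them (falls all the way / hardly changes / rises all the way / falls, then rises / rises, then falls)

Two of us dispute how near each flask comes to that ceiling.

My colleague holds the line view: G makes J at a steady rate. From 5.00 h to 20.0 h in theta she reads 1.97 mM h⁻¹. The ceiling then takes 22.9 h, which is less than 30 h. So she gives 45.0 mM for the intervals 2.0 h, 4.0 h and 8.0 h. In north-east the third portion lands at the asked time, so she gives 28.3 mM there.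

I work with the fraction left. In theta, after the last portion, E falls from 73 % at 5.00 h to 5 % at 25.0 h. That reading gives a clearing half-life of 5.17 h: the time in which the E present halves at this loading of G, averaged over that stretch of theta. I treat it as a pseudo-first-order half-life, and it carries the scatter of the readings.

In west, I reckon the first portion less D at 11.7 mM. The last portion then has 2.71 half-lives to clear. Halving through the intervals, I reckon 3.63 mM of E at the end. So I put c_J in west at 41.4 mM, less than the ceiling she gives.

The forecast stands on my side of the dispute, by its own route: “It fits saturation kinetics”. It gives 0.044 M, 0.044 M, 0.0423 M and 0.0275 M, and says the row falls all the way. Its west figure lies above mine.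

The flasks give 0.0437 M, 0.0432 M, 0.0409 M and 0.0262 M: falls all the way. The forecast holds.

    E + G → J + G, rate k1*[E]*[G]/(1 + ([E]/Km1)) (29.0 mM, k = 210 M⁻¹ min⁻¹)
    E + D → Z (k = 1.10 M⁻¹ min⁻¹)

West holds 8.20 % of E at 30 h, and the half-life gave 7.27 %. For north-east, with two portions counted, it gives 4.88 %, and that flask holds 4.30 %. The line view keeps the early theta stretch, where J gained 24 percentage points and then 20 points per 5.00 h, before 9 points late on. In north-west, E + D → Z ran while D was there, with the midpoint of its turnover at 0.721 h and 100 % of it done by 15.0 h. E → J ran on with G at 100 %, its midpoint at 9.50 h.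

The readings come from a simulation with constants of no real substance, and the scatter is random.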